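**Assumption:** 2-(benzyloxy)-N-methoxy-N-methylacetamide (18) and 1-ethoxyprop-1-yne (1) are treated as purchasable. Intermediate 13 forms as a racemate, which is of no consequence because its only stereocentre is destroyed in the following ring opening.

## Analysis of the target

The target is a flavonol: a 4H-chromen-4-one (benzo ring A fused to pyranone ring C) carrying an aryl ring B at C2 and a hydroxyl at C3. It has no stereocentre, so the whole problem is one of substitution pattern and protecting-group logic. Ring A is fully substituted: oxygen at C5, C7 and C8a alternates with methyl at C6 and C8, and C4a carries the C4 carbonyl. Ring B holds a single methyl ether at C4' between two free hydroxyls, so no global Lewis-acid dealkylation can be used at the end and all temporary oxygen protection has to be removable by hydrogenolysis or mild base. The free polyphenol and the 3-hydroxypyranone are sensitive to base and air, which argues for unmasking them last. The main difficulty is ring A: placing exactly two C-methyl groups on a phloroglucinol core is unselective, so it is better to assemble the ring with both methyls already in place. The strategy rests on the fact that this alternating pattern maps onto a vinylketene–ynol ether benzannulation. C8a–O comes from the ketene carbonyl, C7–O and C8–Me from a siloxypropyne, C5–O and C6–Me from a 3-alkoxy-2-methylcyclobutenone, and the only unsubstituted ring carbon becomes C4a.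

## Retrosynthetic reasoning

**28 to 27.** The last operation removes four benzyl groups (at O3, O5, O3' and O5') by hydrogenolysis. Benzyl is chosen because the C4' methyl ether must survive every unmasking step; 27 already has its C7 hydroxyl free.

**27 to 20 and 25.** Ring C is cut at O1–C2 and C2–C3, which is the Allan–Robinson disconnection into the o-hydroxyaryl α-benzyloxymethyl ketone 20 and the ring B anhydride 25. The C3 oxygen is carried in the ketone from the start, so no late C3 oxidation is needed. A chalcone route would pass through a ketone flanked on both sides by ring substituents, a situation in which alkaline peroxide closure tends to give the five-membered aurone instead. The forward reaction must aroylate, shift the acyl group to carbon, and cyclodehydrate; the hydrolytic work-up then also removes the silyl group at O7. Anhydride 25 is cut at its central C–O bond into acid 23 and the acid chloride 24 made from that same acid, and 23 goes back through ester 22 to the commercial gallate derivative 21.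

**20 to 17 and 18, and 17 to 16.** The C4–C4a bond is cut with the ring carbon as the nucleophile. Lewis-acid acylation or an acid-promoted acyl shift is avoided for two reasons: the benzyl ether next to C4a becomes chelated to the new ketone and is then easily stripped, and a benzyloxyacetyl cation can close onto its own phenyl ring. Instead the single ring hydrogen of 16 is exchanged for bromine (17), bromine for lithium, and the aryllithium is acylated by the amide 18, which stops at the ketone stage. Bromination is unambiguous because 16 has only one free ring position.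

**16 to 7 and 11 (key disconnection).** Three ring A bonds are cut at once: C8a–C8, C7–C6 and C8a–C4a. This returns a four-carbon unit, cyclobutenone 7 (C8a, C6, C5, C4a with the C6 methyl and the C5 benzyloxy group), and a two-carbon unit, siloxyalkyne 11 (C8 with its methyl, C7 with its silyloxy group). The gain is that every substituent of ring A is fixed by the components, the three oxygens emerge differently masked (free OH, benzyl ether, silyl ether), and the free hydroxyl sits next to the only open carbon, exactly where ring C has to be attached. The forward reaction must deliver one orientation in the ketene–alkyne union.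

**7 to 1 and 2.** The benzyl enol ether 7 comes from the acidic enol 6 by O-alkylation. 6 comes from the ethyl enol ether 5 by hydrolysis, 5 from the dichloride 4 by reduction, and 4 from a [2+2] cycloaddition of dichloroketene 3 (generated from 2) with the ynol ether 1. The polarisation of 1 places the methyl group at C2 and the alkoxy group at C3.

**11 to 8.** The siloxyalkyne is the O-silylated form of ynolate 10, which arises from ester 8 by one-carbon homologation through the dibromo enolate 9.

## Alternatives that were turned down

**Alternative 1: aryne insertion to install O1 and C4 on ring A.** The disconnection cuts O1–C8a and C4–C4a together, leading to an aryne precursor, 3,5-bis(benzyloxy)-2,4-dimethyl-6-(trimethylsilyl)phenyl trifluoromethanesulfonate (A2), and the acid (Z)-2-(benzyloxy)-3-[3,5-bis(benzyloxy)-4-methoxyphenyl]prop-2-enoic acid (A3).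
- Forward key step: CsF releases the aryne from A2; the carboxylate oxygen of A3 adds to C8a and the resulting aryl anion at C4a takes over the acyl group. The product is the 2'-hydroxy-α-benzyloxychalcone A1, which would still need oxidative closure of ring C and hydrogenolysis to reach 28.
- For it: it is highly convergent, both ring A–ring C bonds form in one step, the benzyloxy group next to C4a directs the nucleophile to the distal aryne carbon, and the C3 oxygen is already present. On late-stage convergence it is stronger than the chosen route.
- Against it: A2 is a hexasubstituted benzene that itself presupposes a selectively dimethylated, selectively protected ring A, so the real problem is only moved. The aryne is hindered on both sides. The aryl anion can be protonated by the acid before the acyl shift, which ends in a simple aryl ester. A1 still has to close in the six-membered mode and be oxidised in the presence of five benzyl ethers.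
- Comparison: the chosen strategy builds ring A from acyclic pieces in one step and then attaches the acyl carbon by a predictable organolithium acylation, for a shorter overall sequence.

**Alternative 2: biomimetic Claisen cyclisation of a polyketide chain.** The disconnection cuts C4a–C8a and unravels ring A into the triketo ester methyl (E)-9-[3,5-bis(benzyloxy)-4-methoxyphenyl]-2,4-dimethyl-3,5,7-trioxonon-8-enoate (A5).
- Forward key step: Mg(OMe)2 makes the C4a methylene attack the ester carbonyl in a six-membered Claisen closure, and aromatisation gives the chalcone A4.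
- For it: ring A appears with all three oxygens and both methyls and without any protecting group, and its symmetry removes any regiochemical question in the later pyranone closure. In protecting-group economy on ring A it is better than the chosen route.
- Against it: A5 is a mixture of tautomers and epimers that must be assembled by iterated enolate acylations. It has competing closure modes (aldol condensation to a resorcylate, lactonisation to a pyranone, conjugate addition into the enone). A4 lacks the C3 oxygen and carries three free phenols, so cyclisation, dehydrogenation and C3 hydroxylation would follow, and the usual alkaline peroxide shortcut is unreliable for a chalcone substituted on both sides of the carbonyl.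
- Comparison: the chosen route has the C3 oxygen in place before ring C is closed and passes only through stable, well-defined intermediates.

**Alternative 3: thermal ketoester condensation closing ring C at C4a.** The disconnection cuts C4–C4a and O1–C2, leading to 2,4-dimethylbenzene-1,3,5-triol (A7) and ethyl 2-(benzyloxy)-3-[3,5-bis(benzyloxy)-4-methoxyphenyl]-3-oxopropanoate (A8).
- Forward key step: heating A7 and A8 together without solvent or catalyst acylates the only free ring carbon with the ester group and condenses a flanking hydroxyl with the aryl ketone. This gives the flavone A6, one hydrogenolysis away from 28.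
- For it: it is the shortest route by a clear margin, the symmetry of A7 removes all regiochemical questions, and the C3 oxygen is in place. On step count it beats the chosen strategy.
- Against it: A7 is not trivially available, since direct C-methylation of the symmetrical triphenol core gives mixtures of mono-, di-, tri- and geminally methylated products, and A7 is air-sensitive. The melt needs temperatures at which benzyl ethers and the α-benzyloxy ketoester are at risk. Attack at the ketone carbonyl, leading to a coumarin, competes with attack at the ester. Uncatalysed condensations of this kind on hindered phenols are typically low-yielding.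
- Comparison: the chosen strategy is longer, but it offers unambiguous placement of both methyl groups by the choice of components, bond formation under controlled conditions, and three differently masked oxygens that make the later acylation clean.

Key step: step 6

## Route

**Step 1**
Reactants: 1 1-ethoxyprop-1-yne; 2 trichloroacetyl chloride
Product: 4 4,4-dichloro-3-ethoxy-2-methylcyclobut-2-en-1-one, via dichloroketene 3 (not isolated)
Conditions: Zn–Cu couple, Et2O–DME, 0 °C → rt, slow addition of 2
Reagents that add atoms: none
Why: Zinc dechlorinates 2 to dichloroketene, which undergoes a [2+2] cycloaddition with the ynol ether; the ketene carbonyl carbon bonds to the nucleophilic methyl-bearing alkyne carbon, which fixes the 2-methyl-3-ethoxy pattern, and DME ties up ZnCl2 so the acid-sensitive alkyne is not polymerised.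

**Step 2**
Reactants: 4 4,4-dichloro-3-ethoxy-2-methylcyclobut-2-en-1-one
Product: 5 3-ethoxy-2-methylcyclobut-2-en-1-one
Conditions: Zn dust, AcOH, TMEDA, EtOH, 0 °C → rt
Reagents that add atoms: none
Why: Reductive dechlorination of an α,α-dichloroketone by zinc in buffered acetic acid is the standard follow-up to dichloroketene cycloadditions and leaves the vinylogous ester untouched.

**Step 3**
Reactants: 5 3-ethoxy-2-methylcyclobut-2-en-1-one
Product: 6 3-hydroxy-2-methylcyclobut-2-en-1-one (enol form of 2-methylcyclobutane-1,3-dione)
Conditions: 1 M aq. HCl, THF, 0 °C → rt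
Reagents that add atoms: water, O
Why: Acid hydrolysis of a vinylogous ester by addition of water at C3 and loss of ethanol; the product is a strongly acidic, enolised 1,3-dione that can be isolated by extraction.

**Step 4**
Reactants: 6 3-hydroxy-2-methylcyclobut-2-en-1-one
Product: 7 3-(benzyloxy)-2-methylcyclobut-2-en-1-one
Conditions: BnOH, PPh3, DIAD, THF, 0 °C → rt
Reagents that add atoms: benzyl alcohol, OCc1ccccc1
Why: Mitsunobu alkylation, in which the acidic enol is an ideal pronucleophile and reacts at oxygen; the neutral conditions avoid the C-alkylation and ring cleavage that a basic alkylation of the strained dione could cause.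

**Step 5**
Reactants: 8 ethyl acetate
Product: 11 triisopropyl(prop-1-yn-1-yloxy)silane, via lithium 1,1-dibromoprop-1-en-2-olate 9 (not isolated), via lithium prop-1-yn-1-olate 10 (not isolated)
Conditions: CH2Br2, lithium 2,2,6,6-tetramethylpiperidide, THF, −78 °C; 8; LiN(SiMe3)2; n-BuLi, −78 °C → rt; TIPSCl, −78 → 0 °C
Reagents that add atoms: dibromomethane, BrCBr; triisopropylsilyl chloride, CC(C)[Si](Cl)(C(C)C)C(C)C
Why: Kowalski ester homologation stopped at the ynolate: dibromomethyllithium adds to the ester, the dibromo enolate 9 undergoes bromine–lithium exchange and 1,2-methyl shift with loss of LiBr to ynolate 10, and the bulky silyl chloride traps it on oxygen.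

**Step 6**
Reactants: 7 3-(benzyloxy)-2-methylcyclobut-2-en-1-one; 11 triisopropyl(prop-1-yn-1-yloxy)silane
Product: 16 5-(benzyloxy)-2,4-dimethyl-3-[(triisopropylsilyl)oxy]phenol, via vinylketene 12 (not isolated), via vinylcyclobutenone 13 (not isolated), via dienylketene 14 (not isolated), via cyclohexadienone 15 (not isolated)
Conditions: 11 (1.5 equiv), toluene, 80 °C then 110 °C, sealed tube, argon
Reagents that add atoms: none
Why: Heating opens 7 by a conrotatory four-electron electrocyclic reaction (C1–C4 bond) to vinylketene 12. Siloxyalkyne 11 then adds across the ketene C=C bond in a [2+2] cycloaddition, its methyl-bearing carbon to the ketene carbonyl carbon (C8a–C8) and its oxygen-bearing carbon to the methyl-bearing ketene carbon (C7–C6), to give 13. A second four-electron ring opening turns 13 into dienylketene 14; the rotamer with the alkenyl group turned outward cannot cyclise and recloses to 13, so the sequence drains through the (3E) isomer. Ring A is closed by a thermal disrotatory six-electron electrocyclisation of 14 (C8a–C4a bond) to dienone 15, whose enolisation to phenol 16 makes the cascade irreversible. The closest known reaction type is the Danheiser benzannulation of cyclobutenones with siloxyalkynes to monosilylated resorcinols; the 3-alkoxy substituent on the four-membered ring is the less explored variable. No stereocentre is formed in 16, and the quaternary carbon of racemic 13 disappears on ring opening. The step needs one orientation in the [2+2] event, which the polarisation of 11 secures: the oxygen lone pair makes the methyl-bearing carbon the nucleophile and the ketene carbonyl carbon is the only strongly electrophilic site, while a direct [4+2] union is disfavoured because diene and alkyne are both electron-rich. An excess of 11 and moderate dilution keep 12 from dimerising or acylating the product phenol.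

**Step 7**
Reactants: 16 5-(benzyloxy)-2,4-dimethyl-3-[(triisopropylsilyl)oxy]phenol
Product: 17 3-(benzyloxy)-2-bromo-4,6-dimethyl-5-[(triisopropylsilyl)oxy]phenol
Conditions: NBS, CH2Cl2, −40 → 0 °C
Reagents that add atoms: N-bromosuccinimide, O=C1CCC(=O)N1Br
Why: Electrophilic aromatic bromination of a very electron-rich phenol that has a single ring hydrogen, ortho to the hydroxyl and to the benzyloxy group and para to the silyloxy group, so only one product is possible.

**Step 8**
Reactants: 17 3-(benzyloxy)-2-bromo-4,6-dimethyl-5-[(triisopropylsilyl)oxy]phenol; 18 2-(benzyloxy)-N-methoxy-N-methylacetamide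
Product: 20 2-(benzyloxy)-1-{2-(benzyloxy)-6-hydroxy-3,5-dimethyl-4-[(triisopropylsilyl)oxy]phenyl}ethan-1-one, via dilithio phenolate 19 (not isolated)
Conditions: n-BuLi (2.2 equiv), THF, −78 °C; 18, −78 → 0 °C; aq. NH4Cl
Reagents that add atoms: none
Why: The first equivalent of n-BuLi deprotonates the phenol and the second performs bromine–lithium exchange; the aryllithium adds to the Weinreb amide to give a chelated tetrahedral adduct that releases the ketone only on work-up, so no over-addition occurs and both benzyl ethers and the silyl ether are untouched.

**Step 9**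
Reactants: 21 methyl 3,5-dihydroxy-4-methoxybenzoate
Product: 22 methyl 3,5-bis(benzyloxy)-4-methoxybenzoate
Conditions: BnBr, K2CO3, DMF, 60 °C
Reagents that add atoms: benzyl bromide, BrCc1ccccc1
Why: Williamson ether synthesis on both phenols; the ester and the methyl ether are inert.

**Step 10**
Reactants: 22 methyl 3,5-bis(benzyloxy)-4-methoxybenzoate
Product: 23 3,5-bis(benzyloxy)-4-methoxybenzoic acid
Conditions: NaOH, THF–MeOH–H2O, 60 °C; then aq. HCl
Reagents that add atoms: sodium hydroxide, [Na+].[OH-]
Why: Saponification of a methyl benzoate; the aryl ethers are stable to aqueous base.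

**Step 11**
Reactants: 23 3,5-bis(benzyloxy)-4-methoxybenzoic acid
Product: 24 3,5-bis(benzyloxy)-4-methoxybenzoyl chloride
Conditions: (COCl)2, cat. DMF, CH2Cl2, 0 °C → rt; concentrate
Reagents that add atoms: oxalyl chloride, O=C(Cl)C(=O)Cl
Why: Acid chloride formation through the chloroiminium species generated from DMF and oxalyl chloride; the by-products are gases, and the benzyl and methyl ethers are inert under these conditions, so the crude chloride can be used directly.

**Step 12**
Reactants: 23 3,5-bis(benzyloxy)-4-methoxybenzoic acid; 24 3,5-bis(benzyloxy)-4-methoxybenzoyl chloride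
Product: 25 3,5-bis(benzyloxy)-4-methoxybenzoic anhydride
Conditions: pyridine, CH2Cl2, 0 °C → rt
Reagents that add atoms: none
Why: Acylation of a carboxylate by an acid chloride: pyridine deprotonates 23 and activates 24 as the acylpyridinium ion, so that one molecule of each partner combines to the symmetrical anhydride and pyridinium chloride is washed out.

**Step 13**
Reactants: 20 2-(benzyloxy)-1-{2-(benzyloxy)-6-hydroxy-3,5-dimethyl-4-[(triisopropylsilyl)oxy]phenyl}ethan-1-one; 25 3,5-bis(benzyloxy)-4-methoxybenzoic anhydride
Product: 27 3,5-bis(benzyloxy)-2-[3,5-bis(benzyloxy)-4-methoxyphenyl]-7-hydroxy-6,8-dimethyl-4H-chromen-4-one, via silyl-protected flavone 26 (not isolated)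
Conditions: 25 (4 equiv), Et3N, 160 °C, sealed tube; then KOH, EtOH–H2O, reflux; aq. HCl work-up
Reagents that add atoms: none
Why: Allan–Robinson flavone synthesis in its amine-base variant: O-aroylation of the phenol, transfer of the aroyl group to the α-carbon of the benzyloxymethyl ketone, attack of the phenol oxygen on the aroyl carbonyl and dehydration close ring C with the C3 oxygen in place. The alkaline work-up hydrolyses excess anhydride and any aryl ester and cleaves the silyl ether of the acidic C7 phenol, so that the outcome converges on 27 whether or not the silyl group survives the melt.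

**Step 14**
Reactants: 27 3,5-bis(benzyloxy)-2-[3,5-bis(benzyloxy)-4-methoxyphenyl]-7-hydroxy-6,8-dimethyl-4H-chromen-4-one
Product: 28 6,8-di-C-methylmyricetin 4'-methyl ether (3,5,7-trihydroxy-2-(3,5-dihydroxy-4-methoxyphenyl)-6,8-dimethyl-4H-chromen-4-one)
Conditions: H2 (1 atm), Pd/C, THF–MeOH, rt
Reagents that add atoms: none
Why: Catalytic hydrogenolysis removes all four benzyl ethers under neutral conditions; the methyl ether and the chromone double bond are not affected at atmospheric pressure.

## Compound list

1 | 1-ethoxyprop-1-yne | CCOC#CC | starting material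
2 | trichloroacetyl chloride | ClC(=O)C(Cl)(Cl)Cl | starting material
3 | dichloroketene | O=C=C(Cl)Cl | intermediate (not isolated)
4 | 4,4-dichloro-3-ethoxy-2-methylcyclobut-2-en-1-one | CCOC1=C(C)C(=O)C1(Cl)Cl | intermediate
5 | 3-ethoxy-2-methylcyclobut-2-en-1-one | CCOC1=C(C)C(=O)C1 | intermediate
6 | 3-hydroxy-2-methylcyclobut-2-en-1-one (enol form of 2-methylcyclobutane-1,3-dione) | CC1=C(O)CC1=O | intermediate
7 | 3-(benzyloxy)-2-methylcyclobut-2-en-1-one | CC1=C(OCc2ccccc2)CC1=O | intermediate
8 | ethyl acetate | CCOC(C)=O | starting material
9 | lithium 1,1-dibromoprop-1-en-2-olate | [Li+].CC([O-])=C(Br)Br | intermediate (not isolated)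
10 | lithium prop-1-yn-1-olate | [Li+].CC#C[O-] | intermediate (not isolated)
11 | triisopropyl(prop-1-yn-1-yloxy)silane | CC#CO[Si](C(C)C)(C(C)C)C(C)C | intermediate
12 | 3-(benzyloxy)-2-methylbuta-1,3-dien-1-one (vinylketene) | O=C=C(C)C(=C)OCc1ccccc1 | intermediate (not isolated)
13 | 4-[1-(benzyloxy)ethenyl]-2,4-dimethyl-3-[(triisopropylsilyl)oxy]cyclobut-2-en-1-one (racemic) | CC1=C(O[Si](C(C)C)(C(C)C)C(C)C)C(C)(C(=C)OCc2ccccc2)C1=O | intermediate (not isolated)
14 | (3E)-5-(benzyloxy)-2,4-dimethyl-3-[(triisopropylsilyl)oxy]hexa-1,3,5-trien-1-one (dienylketene) | O=C=C(C)/C(O[Si](C(C)C)(C(C)C)C(C)C)=C(C)\C(=C)OCc1ccccc1 | intermediate (not isolated)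
15 | 5-(benzyloxy)-2,4-dimethyl-3-[(triisopropylsilyl)oxy]cyclohexa-2,4-dien-1-one | CC1=C(O[Si](C(C)C)(C(C)C)C(C)C)C(C)=C(OCc2ccccc2)CC1=O | intermediate (not isolated)
16 | 5-(benzyloxy)-2,4-dimethyl-3-[(triisopropylsilyl)oxy]phenol | Cc1c(O)cc(OCc2ccccc2)c(C)c1O[Si](C(C)C)(C(C)C)C(C)C | intermediate
17 | 3-(benzyloxy)-2-bromo-4,6-dimethyl-5-[(triisopropylsilyl)oxy]phenol | Cc1c(O)c(Br)c(OCc2ccccc2)c(C)c1O[Si](C(C)C)(C(C)C)C(C)C | intermediate
18 | 2-(benzyloxy)-N-methoxy-N-methylacetamide | CON(C)C(=O)COCc1ccccc1 | starting material
19 | lithium 3-(benzyloxy)-2-lithio-4,6-dimethyl-5-[(triisopropylsilyl)oxy]phenolate | [Li]c1c(O[Li])c(C)c(O[Si](C(C)C)(C(C)C)C(C)C)c(C)c1OCc1ccccc1 | intermediate (not isolated)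
20 | 2-(benzyloxy)-1-{2-(benzyloxy)-6-hydroxy-3,5-dimethyl-4-[(triisopropylsilyl)oxy]phenyl}ethan-1-one | Cc1c(O)c(C(=O)COCc2ccccc2)c(OCc2ccccc2)c(C)c1O[Si](C(C)C)(C(C)C)C(C)C | intermediate
21 | methyl 3,5-dihydroxy-4-methoxybenzoate | COC(=O)c1cc(O)c(OC)c(O)c1 | starting material
22 | methyl 3,5-bis(benzyloxy)-4-methoxybenzoate | COC(=O)c1cc(OCc2ccccc2)c(OC)c(OCc2ccccc2)c1 | intermediate
23 | 3,5-bis(benzyloxy)-4-methoxybenzoic acid | COc1c(OCc2ccccc2)cc(C(=O)O)cc1OCc1ccccc1 | intermediate
24 | 3,5-bis(benzyloxy)-4-methoxybenzoyl chloride | COc1c(OCc2ccccc2)cc(C(=O)Cl)cc1OCc1ccccc1 | intermediate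
25 | 3,5-bis(benzyloxy)-4-methoxybenzoic anhydride | COc1c(OCc2ccccc2)cc(C(=O)OC(=O)c2cc(OCc3ccccc3)c(OC)c(OCc3ccccc3)c2)cc1OCc1ccccc1 | intermediate
26 | 3,5-bis(benzyloxy)-2-[3,5-bis(benzyloxy)-4-methoxyphenyl]-6,8-dimethyl-7-[(triisopropylsilyl)oxy]-4H-chromen-4-one | COc1c(OCc2ccccc2)cc(-c2oc3c(C)c(O[Si](C(C)C)(C(C)C)C(C)C)c(C)c(OCc4ccccc4)c3c(=O)c2OCc2ccccc2)cc1OCc1ccccc1 | intermediate (not isolated)
27 | 3,5-bis(benzyloxy)-2-[3,5-bis(benzyloxy)-4-methoxyphenyl]-7-hydroxy-6,8-dimethyl-4H-chromen-4-one | COc1c(OCc2ccccc2)cc(-c2oc3c(C)c(O)c(C)c(OCc4ccccc4)c3c(=O)c2OCc2ccccc2)cc1OCc1ccccc1 | intermediate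
28 | 6,8-di-C-methylmyricetin 4'-methyl ether | COc1c(O)cc(-c2oc3c(C)c(O)c(C)c(O)c3c(=O)c2O)cc1O | target

## Step count and least certain steps

Total: 14 steps. Longest linear sequence: 9 steps (steps 1, 2, 3, 4, 6, 7, 8, 13, 14).

**Step 6 (key step).** The bimolecular capture of the electron-rich ketene 12 by 11 has to outrun self-condensation of the ketene and O-acylation of the phenol already formed. The temperature needed to open the alkoxy-substituted four-membered ring may also approach that at which the siloxyalkyne isomerises by a 1,3-silyl shift.

The fallback separates ketene generation from heating. It sets out from 11 and comes back at 13 and then 16. Commercial ethyl 2-methylacetoacetate is O-benzylated under Mitsunobu conditions to ethyl (E)-3-(benzyloxy)-2-methylbut-2-enoate F1. Saponification with LiOH gives (E)-3-(benzyloxy)-2-methylbut-2-enoic acid F2. Neutral treatment with 1-chloro-N,N,2-trimethylprop-1-en-1-amine gives (E)-3-(benzyloxy)-2-methylbut-2-enoyl chloride F3; the double-bond geometry is of no consequence. Slow addition of F3 to Et3N and an excess of 11 at 0 °C to rt generates 12 by 1,4-dehydrochlorination at low stationary concentration, and the [2+2] adduct 13 is isolated. Heating 13 alone in dilute toluene then completes the ring opening, electrocyclisation and enolisation to 16, with no free ketene 12 or alkyne present.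

**Step 8.** The hindered aryllithium may be quenched by proton transfer from the α-position of 18 (net loss of bromine), may be alkylated by the 1-bromobutane formed in the exchange, or the exchange on the electron-rich phenolate may be slow.

The fallback reverses the polarity and avoids the aryllithium. It sets out from 16 and comes back at 20. Magnesium-mediated ortho-formylation (MgCl2, Et3N, paraformaldehyde, MeCN, reflux) at the only free position gives 2-(benzyloxy)-6-hydroxy-3,5-dimethyl-4-[(triisopropylsilyl)oxy]benzaldehyde F4. Addition of (benzyloxymethyl)lithium, made from tributyl[(benzyloxy)methyl]stannane and n-BuLi and used in excess, gives racemic 2-(benzyloxy)-1-{2-(benzyloxy)-6-hydroxy-3,5-dimethyl-4-[(triisopropylsilyl)oxy]phenyl}ethan-1-ol F5. Oxidation of this benzylic alcohol with MnO2 gives 20.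

**Step 13.** The melt may cause thermal degradation, the acyl transfer of the doubly ortho-substituted ketone may stop at the O-aroyl ester or the diketone, and the alkaline work-up may open the pyranone ring.

The fallback is the stepwise Baker–Venkataraman sequence under mild conditions. It sets out from 20 and 24 and comes back at 26 and then 27. Aroylation of 20 with the acid chloride 24 in pyridine with DMAP gives 2-[2-(benzyloxy)acetyl]-3-(benzyloxy)-4,6-dimethyl-5-[(triisopropylsilyl)oxy]phenyl 3,5-bis(benzyloxy)-4-methoxybenzoate F6. LiN(SiMe3)2 in THF (−78 → 0 °C) moves the aroyl group to carbon and gives 2-(benzyloxy)-1-{2-(benzyloxy)-6-hydroxy-3,5-dimethyl-4-[(triisopropylsilyl)oxy]phenyl}-3-[3,5-bis(benzyloxy)-4-methoxyphenyl]propane-1,3-dione F7. Catalytic TsOH in warm toluene cyclodehydrates F7 to 26, and Bu4NF in THF removes the silyl group to give 27.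

**Step 4.** Alkylation may take place at carbon instead of oxygen, or the strained dione may be opened by the nucleophiles present.

The fallback forms the C3–O bond by exchange instead of forming the O–CH2 bond by alkylation. It sets out from 5 and comes back at 7, bypassing 6. Enol ether 5 is heated with excess benzyl alcohol and catalytic camphorsulfonic acid in toluene under reduced pressure, so that ethanol is removed and the vinylogous transesterification is driven to 7. No new compound is formed on the way.

## Further compounds

F1 | step 6 | ethyl (E)-3-(benzyloxy)-2-methylbut-2-enoate | CCOC(=O)/C(C)=C(\C)OCc1ccccc1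
F2 | step 6 | (E)-3-(benzyloxy)-2-methylbut-2-enoic acid | OC(=O)/C(C)=C(\C)OCc1ccccc1
F3 | step 6 | (E)-3-(benzyloxy)-2-methylbut-2-enoyl chloride | ClC(=O)/C(C)=C(\C)OCc1ccccc1
F4 | step 8 | 2-(benzyloxy)-6-hydroxy-3,5-dimethyl-4-[(triisopropylsilyl)oxy]benzaldehyde | Cc1c(O)c(C=O)c(OCc2ccccc2)c(C)c1O[Si](C(C)C)(C(C)C)C(C)C
F5 | step 8 | 2-(benzyloxy)-1-{2-(benzyloxy)-6-hydroxy-3,5-dimethyl-4-[(triisopropylsilyl)oxy]phenyl}ethan-1-ol (racemic) | Cc1c(O)c(C(O)COCc2ccccc2)c(OCc2ccccc2)c(C)c1O[Si](C(C)C)(C(C)C)C(C)C
F6 | step 13 | 2-[2-(benzyloxy)acetyl]-3-(benzyloxy)-4,6-dimethyl-5-[(triisopropylsilyl)oxy]phenyl 3,5-bis(benzyloxy)-4-methoxybenzoate | Cc1c(OC(=O)c2cc(OCc3ccccc3)c(OC)c(OCc3ccccc3)c2)c(C(=O)COCc2ccccc2)c(OCc2ccccc2)c(C)c1O[Si](C(C)C)(C(C)C)C(C)C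
F7 | step 13 | 2-(benzyloxy)-1-{2-(benzyloxy)-6-hydroxy-3,5-dimethyl-4-[(triisopropylsilyl)oxy]phenyl}-3-[3,5-bis(benzyloxy)-4-methoxyphenyl]propane-1,3-dione (racemic) | Cc1c(O)c(C(=O)C(OCc2ccccc2)C(=O)c2cc(OCc3ccccc3)c(OC)c(OCc3ccccc3)c2)c(OCc2ccccc2)c(C)c1O[Si](C(C)C)(C(C)C)C(C)C
F0 | step 4 | none | none
A1 | alternative 1 | (Z)-2-(benzyloxy)-3-[3,5-bis(benzyloxy)-4-methoxyphenyl]-1-[4,6-bis(benzyloxy)-2-hydroxy-3,5-dimethylphenyl]prop-2-en-1-one | Cc1c(O)c(C(=O)/C(OCc2ccccc2)=C/c2cc(OCc3ccccc3)c(OC)c(OCc3ccccc3)c2)c(OCc2ccccc2)c(C)c1OCc1ccccc1
A2 | alternative 1 | 3,5-bis(benzyloxy)-2,4-dimethyl-6-(trimethylsilyl)phenyl trifluoromethanesulfonate | Cc1c(OCc2ccccc2)c(C)c(OS(=O)(=O)C(F)(F)F)c([Si](C)(C)C)c1OCc1ccccc1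
A3 | alternative 1 | (Z)-2-(benzyloxy)-3-[3,5-bis(benzyloxy)-4-methoxyphenyl]prop-2-enoic acid | OC(=O)/C(OCc1ccccc1)=C/c1cc(OCc2ccccc2)c(OC)c(OCc2ccccc2)c1
A4 | alternative 2 | (E)-3-[3,5-bis(benzyloxy)-4-methoxyphenyl]-1-(2,4,6-trihydroxy-3,5-dimethylphenyl)prop-2-en-1-one | Cc1c(O)c(C)c(O)c(C(=O)/C=C/c2cc(OCc3ccccc3)c(OC)c(OCc3ccccc3)c2)c1O
A5 | alternative 2 | methyl (E)-9-[3,5-bis(benzyloxy)-4-methoxyphenyl]-2,4-dimethyl-3,5,7-trioxonon-8-enoate (mixture of epimers and tautomers) | COC(=O)C(C)C(=O)C(C)C(=O)CC(=O)/C=C/c1cc(OCc2ccccc2)c(OC)c(OCc2ccccc2)c1
A6 | alternative 3 | 3-(benzyloxy)-2-[3,5-bis(benzyloxy)-4-methoxyphenyl]-5,7-dihydroxy-6,8-dimethyl-4H-chromen-4-one | COc1c(OCc2ccccc2)cc(-c2oc3c(C)c(O)c(C)c(O)c3c(=O)c2OCc2ccccc2)cc1OCc1ccccc1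
A7 | alternative 3 | 2,4-dimethylbenzene-1,3,5-triol | Cc1c(O)cc(O)c(C)c1O
A8 | alternative 3 | ethyl 2-(benzyloxy)-3-[3,5-bis(benzyloxy)-4-methoxyphenyl]-3-oxopropanoate (racemic) | CCOC(=O)C(OCc1ccccc1)C(=O)c1cc(OCc2ccccc2)c(OC)c(OCc2ccccc2)c1
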